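**Retrosynthetic overview**
- The target is the 8,8''-linked dimer of 5-hydroxy-7-methoxy-2-(4-hydroxyphenyl)chromen-4-one. The last disconnections are ether cleavage and then both pyranone rings C and C'' (O1–C2 and O1''–C2''), from a bis-chalcone made from a 3,3'-diacetyl-2,2'-biphenol and 4-(benzyloxy)benzaldehyde (rings B and B'').
- The strategy rests on ring A'' (C4a''–C5''–C6''–C7''–C8''–C8a''). It carries three different oxygens in a 1,3,5 relation (O1'' on C8a'', OMe on C7'', OH on C5''), and the hindered C8–C8'' bond sits between the first two. A 3-alkoxycyclobutenone plus an alkoxyacetylene gives this pattern with the three oxygens already told apart.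
- Key disconnection: ring A'' is grown on the existing aryl–carbon bond from a 4-aryl-3-methoxycyclobutenone and ethoxyacetylene. Bonds C4a''–C8a'' and C5''–C6'' come from a [2+2], and C8''–C8a'' from a six-electron closure.
- The cyclobutenone comes from an arylketene and methoxyacetylene. The arylketene comes from the arylacetic acid, made from 2-hydroxy-4,6-dimethoxybenzaldehyde (ring A) by benzylation and one-carbon homologation.
- Ring order: ring A (purchased), the four-membered ring, ring A'', then rings C and C'' together; rings B and B'' arrive with the aldehyde.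

Key step: step 8

Assumption: the SMILES fixes no configuration at the C8–C8'' axis, so the target and every biaryl from step 8 onward are planned as racemates.

**Step 1**
Reactants: 1 2-hydroxy-4,6-dimethoxybenzaldehyde
Product: 2 2-(benzyloxy)-4,6-dimethoxybenzaldehyde
Conditions: BnBr, K2CO3, DMF, 60 °C
Reagents that add atoms: benzyl bromide, BrCc1ccccc1
Why: Williamson etherification of the phenoxide, which K2CO3 in DMF frees from its hydrogen bond to the aldehyde, should be clean because no other acidic site is present.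

**Step 2**
Reactants: 2 2-(benzyloxy)-4,6-dimethoxybenzaldehyde
Product: 3 1-(benzyloxy)-3,5-dimethoxy-2-(2-methoxyethenyl)benzene (E/Z mixture)
Conditions: MeOCH2PPh3Cl, KOtBu, THF, 0 °C to rt
Reagents that add atoms: (methoxymethyl)triphenylphosphonium chloride, [Cl-].COC[P+](c1ccccc1)(c1ccccc1)c1ccccc1
Why: Wittig olefination with the unstabilized methoxymethylene ylide adds the carbon that becomes C8a'' and is reactive enough for the di-ortho-substituted, electron-rich aldehyde, the alkene geometry being of no consequence.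

**Step 3**
Reactants: 3 1-(benzyloxy)-3,5-dimethoxy-2-(2-methoxyethenyl)benzene
Product: 4 2-[2-(benzyloxy)-4,6-dimethoxyphenyl]acetaldehyde
Conditions: 2 M HCl, THF, 40 °C
Reagents that add atoms: water, O
Why: Acid hydrolysis of the enol ether (protonation at the benzylic carbon, hydration of the oxocarbenium ion, loss of methanol) should give the arylacetaldehyde under conditions that leave benzyl and methyl aryl ethers intact.

**Step 4**
Reactants: 4 2-[2-(benzyloxy)-4,6-dimethoxyphenyl]acetaldehyde
Product: 5 2-[2-(benzyloxy)-4,6-dimethoxyphenyl]acetic acid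
Conditions: NaClO2, NaH2PO4, 2-methyl-2-butene (large excess), t-BuOH/H2O, 0 °C to rt
Reagents that add atoms: sodium chlorite, [Na+].[O-]Cl=O
Why: Pinnick oxidation converts the aldehyde into the acid without touching the benzyl ether, and the excess alkene should remove HOCl before it chlorinates the phloroglucinol-type ring.

**Step 5**
Reactants: 5 2-[2-(benzyloxy)-4,6-dimethoxyphenyl]acetic acid
Product: 6 2-[2-(benzyloxy)-4,6-dimethoxyphenyl]acetyl chloride
Conditions: (COCl)2, cat. DMF, CH2Cl2, 0 °C to rt; concentrate, use crude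
Reagents that add atoms: oxalyl chloride, O=C(Cl)C(Cl)=O
Why: DMF-catalysed acyl chloride formation is fast at 0 °C, and immediate use of the crude chloride should forestall debenzylative lactonization onto the ortho oxygen.

**Step 6**
Reactants: 7 chloroacetaldehyde dimethyl acetal
Product: 10 methoxyacetylene (methoxyethyne), via 1-chloro-2-methoxyethene 8 (not isolated), via sodium methoxyacetylide 9 (not isolated)
Conditions: NaNH2 (3 equiv), liq. NH3, −33 °C; evaporate NH3; cold sat. aq. NaCl, distil into a cold trap (bp about 23 °C)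
Reagents that add atoms: none
Why: Twofold base-induced elimination (methanol, then HCl) with NaNH2 gives the acetylide, which is protonated on aqueous work-up and distilled off as the volatile ynol ether.

**Step 7**
Reactants: 6 2-[2-(benzyloxy)-4,6-dimethoxyphenyl]acetyl chloride; 10 methoxyacetylene
Product: 12 4-[2-(benzyloxy)-4,6-dimethoxyphenyl]-3-methoxycyclobut-2-en-1-one (racemic), via arylketene 11 (not isolated)
Conditions: Et3N (slow addition), 10 (4 equiv), Et2O, 0 °C to rt, closed vessel
Reagents that add atoms: none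
Why: Dehydrochlorination by Et3N gives the arylketene, which undergoes the known ketene–alkoxyacetylene [2+2] cycloaddition with the unsubstituted alkyne carbon bonding to the ketene carbonyl carbon, so that OMe sits at C3 next to the aryl-bearing C4; that stereocenter forms as a racemate and is erased in step 8.

**Step 8**
Reactants: 12 4-[2-(benzyloxy)-4,6-dimethoxyphenyl]-3-methoxycyclobut-2-en-1-one; 13 ethoxyacetylene
Product: 18 2'-(benzyloxy)-4-ethoxy-4',6,6'-trimethoxybiphenyl-2-ol (racemic axis), via vinylketene 14 (not isolated), via vinylcyclobutenone adduct 15 (not isolated), via dienylketene 16 (not isolated), via cyclohexadienone tautomer 17 (not isolated)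
Conditions: 13 (5 equiv), PhMe, sealed tube, 85 °C then 110 °C
Reagents that add atoms: none
Why: Proposed new method: heating should open 12 by conrotatory four-electron electrocyclic cleavage of C1–C4 to vinylketene 14, whose ketene C=C adds ethoxyacetylene in a [2+2] to give 15, and a second four-electron opening then gives dienylketene 16. Ring A'' is closed by thermal disrotatory six-electron electrocyclization of 16, which joins the ketene carbon (C8a'') to the aryl-bearing carbon (C8''), and dienone 17 tautomerizes to phenol 18. The closest known reaction type is the thermal benzannulation of 4-unsubstituted cyclobutenones with alkoxy- or siloxyacetylenes (Danheiser benzannulation); a 4-aryl-3-alkoxycyclobutenone that carries the future biaryl bond has not been used in it. The step needs OEt para and OH ortho to the aryl group, and this follows from the polarization of the ynol ether, whose unsubstituted carbon bonds to the ketene carbonyl carbon. It also needs the vinylketene to spare its own aryl ring, which is secured because both ortho positions carry oxygen (OBn, OMe) so that closure to a naphthol cannot aromatize, while excess ynol ether and staged heating limit ketene dimerization and retro-ene loss of ethylene from 13. No stereocenter survives: those of 12, 15 and 17 are racemic and vanish on aromatization, a dienylketene of the wrong C3=C4 geometry can revert to 15, and the C8–C8'' axis is formed as a racemate.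

**Step 9**
Reactants: 18 2'-(benzyloxy)-4-ethoxy-4',6,6'-trimethoxybiphenyl-2-ol
Product: 19 4-ethoxy-4',6,6'-trimethoxybiphenyl-2,2'-diol
Conditions: H2 (1 atm), Pd/C, EtOAc/MeOH, rt
Reagents that add atoms: none
Why: Hydrogenolysis of the benzyl ether over Pd/C frees the second phenol (the future O1) and should affect nothing else in the molecule.

**Step 10**
Reactants: 19 4-ethoxy-4',6,6'-trimethoxybiphenyl-2,2'-diol
Product: 22 1,1'-(4-ethoxy-2,2'-dihydroxy-4',6,6'-trimethoxybiphenyl-3,3'-diyl)di(ethan-1-one), via biphenyldiyl diacetate 20 (not isolated), via bis(difluoroboron) chelate 21 (not isolated)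
Conditions: Ac2O, BF3·OEt2, AcOH, 90 °C; then aq. MeOH, reflux
Reagents that add atoms: acetic anhydride, CC(=O)OC(C)=O
Why: O-acetylation followed by BF3-promoted Fries rearrangement should place each acetyl group ortho to its hydroxyl (C4a and C4a''), because only that position gives the six-membered difluoroboron chelate, which the aqueous methanol stage hydrolyses.

**Step 11**
Reactants: 22 1,1'-(4-ethoxy-2,2'-dihydroxy-4',6,6'-trimethoxybiphenyl-3,3'-diyl)di(ethan-1-one); 23 4-(benzyloxy)benzaldehyde
Product: 24 (2E,2'E)-1,1'-(4-ethoxy-2,2'-dihydroxy-4',6,6'-trimethoxybiphenyl-3,3'-diyl)bis{3-[4-(benzyloxy)phenyl]prop-2-en-1-one}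
Conditions: 23 (2.5 equiv), KOH, EtOH/H2O, rt
Reagents that add atoms: none
Why: Twofold Claisen–Schmidt condensation (aldol addition, then E1cB dehydration) of the methyl ketones with the non-enolizable aldehyde should give the bis-chalcone with both enone double bonds in the thermodynamically preferred E geometry.

**Step 12**
Reactants: 24 the bis-chalcone
Product: 25 2,2'-bis[4-(benzyloxy)phenyl]-5-ethoxy-5',7,7'-trimethoxy-4H,4'H-[8,8'-bichromene]-4,4'-dione
Conditions: I2 (cat.), DMSO, 130 °C
Reagents that add atoms: none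
Why: Iodine-catalysed oxidative cyclization of 2'-hydroxychalcones in hot DMSO, with DMSO as terminal oxidant, is the standard flavone synthesis and should close both pyranone rings C and C'' by attack of the phenol oxygen on the enone β-carbon, benzyl and alkyl aryl ethers being tolerated.

**Step 13**
Reactants: 25 the protected biflavone
Product: 26 5,5'-dihydroxy-2,2'-bis(4-hydroxyphenyl)-7,7'-dimethoxy-4H,4'H-[8,8'-bichromene]-4,4'-dione (target, racemic axis)
Conditions: BCl3 (excess), C6HMe5, CH2Cl2, −78 °C to rt; then H2O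
Reagents that add atoms: none
Why: BCl3 cleaves the benzyl ethers (benzyl cation trapped by pentamethylbenzene) and, through chelation to the C4 and C4'' carbonyl groups, the peri 5-OMe and 5''-OEt ethers, whereas the non-chelated 7- and 7''-methoxy groups are not activated and should survive.

**Compound list**
1 | 2-hydroxy-4,6-dimethoxybenzaldehyde | COc1cc(O)c(C=O)c(OC)c1 | starting material
2 | 2-(benzyloxy)-4,6-dimethoxybenzaldehyde | COc1cc(OC)c(C=O)c(OCc2ccccc2)c1 | intermediate
3 | 1-(benzyloxy)-3,5-dimethoxy-2-(2-methoxyethenyl)benzene (E/Z mixture) | COC=Cc1c(OC)cc(OC)cc1OCc1ccccc1 | intermediate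
4 | 2-[2-(benzyloxy)-4,6-dimethoxyphenyl]acetaldehyde | O=CCc1c(OC)cc(OC)cc1OCc1ccccc1 | intermediate
5 | 2-[2-(benzyloxy)-4,6-dimethoxyphenyl]acetic acid | OC(=O)Cc1c(OC)cc(OC)cc1OCc1ccccc1 | intermediate
6 | 2-[2-(benzyloxy)-4,6-dimethoxyphenyl]acetyl chloride | ClC(=O)Cc1c(OC)cc(OC)cc1OCc1ccccc1 | intermediate
7 | chloroacetaldehyde dimethyl acetal (2-chloro-1,1-dimethoxyethane) | COC(CCl)OC | starting material
8 | 1-chloro-2-methoxyethene (E/Z mixture, not isolated) | COC=CCl | intermediate
9 | sodium methoxyacetylide (not isolated) | COC#[C-].[Na+] | intermediate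
10 | methoxyacetylene (methoxyethyne) | COC#C | intermediate
11 | [2-(benzyloxy)-4,6-dimethoxyphenyl]ketene (not isolated) | O=C=Cc1c(OC)cc(OC)cc1OCc1ccccc1 | intermediate
12 | 4-[2-(benzyloxy)-4,6-dimethoxyphenyl]-3-methoxycyclobut-2-en-1-one (racemic) | COC1=CC(=O)C1c1c(OC)cc(OC)cc1OCc1ccccc1 | intermediate
13 | ethoxyacetylene (ethoxyethyne) | CCOC#C | starting material
14 | (3Z)-4-[2-(benzyloxy)-4,6-dimethoxyphenyl]-3-methoxybuta-1,3-dien-1-one (not isolated) | O=C=C/C(OC)=C/c1c(OC)cc(OC)cc1OCc1ccccc1 | intermediate
15 | 4-{(Z)-2-[2-(benzyloxy)-4,6-dimethoxyphenyl]-1-methoxyethenyl}-3-ethoxycyclobut-2-en-1-one (racemic, not isolated) | CCOC1=CC(=O)C1/C(OC)=C/c1c(OC)cc(OC)cc1OCc1ccccc1 | intermediate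
16 | (3E,5Z)-6-[2-(benzyloxy)-4,6-dimethoxyphenyl]-3-ethoxy-5-methoxyhexa-1,3,5-trien-1-one (not isolated) | O=C=C/C(OCC)=C\C(OC)=C\c1c(OC)cc(OC)cc1OCc1ccccc1 | intermediate
17 | 6-[2-(benzyloxy)-4,6-dimethoxyphenyl]-3-ethoxy-5-methoxycyclohexa-2,4-dien-1-one (racemic, not isolated) | CCOC1=CC(=O)C(c2c(OC)cc(OC)cc2OCc2ccccc2)C(OC)=C1 | intermediate
18 | 2'-(benzyloxy)-4-ethoxy-4',6,6'-trimethoxybiphenyl-2-ol (racemic axis) | CCOc1cc(O)c(-c2c(OC)cc(OC)cc2OCc2ccccc2)c(OC)c1 | intermediate
19 | 4-ethoxy-4',6,6'-trimethoxybiphenyl-2,2'-diol (racemic axis) | CCOc1cc(O)c(-c2c(O)cc(OC)cc2OC)c(OC)c1 | intermediate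
20 | 4-ethoxy-4',6,6'-trimethoxybiphenyl-2,2'-diyl diacetate (not isolated) | CCOc1cc(OC(C)=O)c(-c2c(OC(C)=O)cc(OC)cc2OC)c(OC)c1 | intermediate
21 | bis(difluoroboron) chelate of 22 (not isolated) | CCOc1cc(OC)c(-c3c(OC)cc(OC)c4C(C)=[O+][B-](F)(F)Oc34)c2O[B-](F)(F)[O+]=C(C)c12 | intermediate
22 | 1,1'-(4-ethoxy-2,2'-dihydroxy-4',6,6'-trimethoxybiphenyl-3,3'-diyl)di(ethan-1-one) (racemic axis) | CCOc1cc(OC)c(-c2c(OC)cc(OC)c(C(C)=O)c2O)c(O)c1C(C)=O | intermediate
23 | 4-(benzyloxy)benzaldehyde | O=Cc1ccc(OCc2ccccc2)cc1 | starting material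
24 | (2E,2'E)-1,1'-(4-ethoxy-2,2'-dihydroxy-4',6,6'-trimethoxybiphenyl-3,3'-diyl)bis{3-[4-(benzyloxy)phenyl]prop-2-en-1-one} (racemic axis) | CCOc1cc(OC)c(-c2c(OC)cc(OC)c(C(=O)/C=C/c3ccc(OCc4ccccc4)cc3)c2O)c(O)c1C(=O)/C=C/c1ccc(OCc2ccccc2)cc1 | intermediate
25 | 2,2'-bis[4-(benzyloxy)phenyl]-5-ethoxy-5',7,7'-trimethoxy-4H,4'H-[8,8'-bichromene]-4,4'-dione (racemic axis) | CCOc1cc(OC)c(-c2c(OC)cc(OC)c3c(=O)cc(-c4ccc(OCc5ccccc5)cc4)oc23)c2oc(-c3ccc(OCc4ccccc4)cc3)cc(=O)c12 | intermediate
26 | 5,5'-dihydroxy-2,2'-bis(4-hydroxyphenyl)-7,7'-dimethoxy-4H,4'H-[8,8'-bichromene]-4,4'-dione (racemic axis) | COc1cc(O)c2c(=O)cc(-c3ccc(O)cc3)oc2c1-c1c(OC)cc(O)c2c(=O)cc(-c3ccc(O)cc3)oc12 | target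

**Step count and risks**
Total step count: 13. Longest linear sequence: 12 steps (steps 1 to 5 and 7 to 13; step 6 makes a reagent on a side branch).

Steps most likely to fail:

1. Step 8 (proposed new method). The ring opening of 12 may need a temperature at which ethoxyacetylene already fragments to ketene and ethylene. Inward rotation of the aryl group may also slow the final closure, so that ketene dimerization takes over. The fallback makes the same vinylketene near 0 °C by known 1,4-dehydrochlorination chemistry and sets out from acid chloride 6.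
   - 6 is added to two equivalents of the lithium enolate of methyl acetate (LiN(iPr)2, THF, −78 °C) to give methyl 4-[2-(benzyloxy)-4,6-dimethoxyphenyl]-3-oxobutanoate F1.
   - Trimethyl orthoformate with catalytic H2SO4 in methanol converts it into methyl (E)-4-[2-(benzyloxy)-4,6-dimethoxyphenyl]-3-methoxybut-2-enoate F2.
   - LiOH in aqueous THF gives (E)-4-[2-(benzyloxy)-4,6-dimethoxyphenyl]-3-methoxybut-2-enoic acid F3.
   - Oxalyl chloride with catalytic DMF gives (E)-4-[2-(benzyloxy)-4,6-dimethoxyphenyl]-3-methoxybut-2-enoyl chloride F4.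
   - Et3N in CH2Cl2 at 0 °C, with ethoxyacetylene 13 present, removes HCl in a 1,4 sense by deprotonation of the benzylic γ-CH2. This is the known route from α,β-unsaturated acid chlorides to vinylketenes.
   - The route is rejoined at vinylketene 14, which should add 13 to give 15. Brief heating in toluene then leads through 16 and 17 to 18.

2. Step 7. Dimerization of the arylketene, decomposition of the volatile methoxyacetylene by the amine hydrochloride, or debenzylative lactonization of the acyl chloride may outrun the cycloaddition. The fallback generates the same ketene without amine or chloride and sets out from aldehyde 2.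
   - Pinnick oxidation (NaClO2, NaH2PO4, 2-methyl-2-butene) gives 2-(benzyloxy)-4,6-dimethoxybenzoic acid F5.
   - Oxalyl chloride gives 2-(benzyloxy)-4,6-dimethoxybenzoyl chloride F6.
   - Excess diazomethane in Et2O at 0 °C gives 1-[2-(benzyloxy)-4,6-dimethoxyphenyl]-2-diazoethan-1-one F7.
   - Irradiation of F7 with blue light (about 450 nm, where the diazo ketone absorbs and a cyclobutenone does not), with methoxyacetylene 10 present, should bring about a Wolff rearrangement.
   - The route is rejoined at arylketene 11, which is trapped as in step 7 to give 12. This path also bypasses steps 2 to 5.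

3. Step 10. The acyl transfer may show poor ortho/para regioselectivity. C6 and C6'' lie para to the hydroxyls between two alkoxy groups and are about as electron-rich as C4a and C4a''. The second acylation may also stall. The fallback fixes the position by directed metalation and sets out from biphenol 19.
   - MOMCl and iPr2NEt in CH2Cl2 give 4-ethoxy-4',6,6'-trimethoxy-2,2'-bis(methoxymethoxy)biphenyl F8.
   - Twofold directed ortho-lithiation (n-BuLi, TMEDA, THF, 0 °C) should occur next to the stronger directing OMOM groups. Quenching with N-methoxy-N-methylacetamide gives 1,1'-[4-ethoxy-4',6,6'-trimethoxy-2,2'-bis(methoxymethoxy)biphenyl-3,3'-diyl]di(ethan-1-one) F9.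
   - HCl in methanol removes both MOM groups, and the route is rejoined at diketone 22.

**Further compounds**
F1 | step 8 | methyl 4-[2-(benzyloxy)-4,6-dimethoxyphenyl]-3-oxobutanoate | COC(=O)CC(=O)Cc1c(OC)cc(OC)cc1OCc1ccccc1
F2 | step 8 | methyl (E)-4-[2-(benzyloxy)-4,6-dimethoxyphenyl]-3-methoxybut-2-enoate | COC(=O)/C=C(/OC)Cc1c(OC)cc(OC)cc1OCc1ccccc1
F3 | step 8 | (E)-4-[2-(benzyloxy)-4,6-dimethoxyphenyl]-3-methoxybut-2-enoic acid | OC(=O)/C=C(/OC)Cc1c(OC)cc(OC)cc1OCc1ccccc1
F4 | step 8 | (E)-4-[2-(benzyloxy)-4,6-dimethoxyphenyl]-3-methoxybut-2-enoyl chloride | ClC(=O)/C=C(/OC)Cc1c(OC)cc(OC)cc1OCc1ccccc1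
F5 | step 7 | 2-(benzyloxy)-4,6-dimethoxybenzoic acid | OC(=O)c1c(OC)cc(OC)cc1OCc1ccccc1
F6 | step 7 | 2-(benzyloxy)-4,6-dimethoxybenzoyl chloride | ClC(=O)c1c(OC)cc(OC)cc1OCc1ccccc1
F7 | step 7 | 1-[2-(benzyloxy)-4,6-dimethoxyphenyl]-2-diazoethan-1-one | [N-]=[N+]=CC(=O)c1c(OC)cc(OC)cc1OCc1ccccc1
F8 | step 10 | 4-ethoxy-4',6,6'-trimethoxy-2,2'-bis(methoxymethoxy)biphenyl | CCOc1cc(OCOC)c(-c2c(OCOC)cc(OC)cc2OC)c(OC)c1
F9 | step 10 | 1,1'-[4-ethoxy-4',6,6'-trimethoxy-2,2'-bis(methoxymethoxy)biphenyl-3,3'-diyl]di(ethan-1-one) | CCOc1cc(OC)c(-c2c(OC)cc(OC)c(C(C)=O)c2OCOC)c(OCOC)c1C(C)=O
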